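The data come from a simulation for an exercise; scatter was added.

Each turn of J + Z -> E takes one J and one Z, so the difference between [Z] and [J] stays where the charge put it. One reading of E therefore gives you both remaining concentrations, as long as the E you read is the E that was made.

| flask | J | Z | Q | time |
|---|---|---|---|---|
| cedar | 0.200 M | 0.300 M | 0.00600 M |  |
| larch | 0.120 M | 0.220 M | 0.00600 M |  |
| alder | 0.200 M | 0.300 M | 0.00900 M |  |
| oak | 0.200 M | 0.900 M | 0.00600 M |  |
| ash | 0.0660 M | 0.0990 M | 0.00600 M | 96 min |

- cedar run (time / min: [E] / M): 19: 0.0424; 38: 0.0627; 58: 0.0739; 77: 0.0852; 96: 0.0867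
- larch run (time / min: [E] / M): 19: 0.0173; 38: 0.0311; 58: 0.0389; 77: 0.0401; 96: 0.0411
- alder run (time / min: [E] / M): 19: 0.0586; 38: 0.0773; 58: 0.0874; 77: 0.0871; 96: 0.0922
- oak run (time / min: [E] / M): 19: 0.0995; 38: 0.1356; 58: 0.1464; 77: 0.1499; 96: 0.1461

(standard deviation of a reading: 0.002 M)

- the power of [Q] that the first rate follows, about the charge of the cedar run; measure it at two percent of J made into E
- the power of [J] that the first rate follows, about the charge of the cedar run; measure it at two percent of J made into E (one fixed amount of E, the same in the runs compared)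
- E in the ash run at 96 min, as a share of the J charged

Let c_J and c_Z be the charges of J and Z, and turn each reading into the dose D = ln[(c_J/c_Z)(c_Z − E)/(c_J − E)]/(c_Z − c_J). This is the integrated second-order law. If the rate is k[J][Z], with k set by the catalyst and free to change with time, then D is the integral of k over time and should not depend on the charges of J and Z.

Now read the row at 19 min. Cedar gives 0.859 M⁻¹. Oak, with its higher Z, gives 0.816 M⁻¹. Larch, with less J and less Z, gives 0.738 M⁻¹, give or take 0.0961 M⁻¹. So I take first order in J and in Z.

Alder reads 1.29 M⁻¹, which is 1.50 times cedar for 1.50 times the Q, so my order in Q is 1.01.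

Read down the cedar column next. D reaches 2.27 M⁻¹ at 96 min, and the last 19.0 min add about 0.0614 M⁻¹ of it.

Ash has cedar's Q, so I give it cedar's dose at 96 min. Its [Z]/[J] then goes to 1.62, which means E = 0.0125 M, or 18.9% of its J.

The forecast, holding that “this is an equilibrium, not catalyst death”, gave 1.3 in Q, 1 in J and 20% for ash; my reckoning gives another number for Q and for ash.

    Q + J + Z → E + Q (9.300 M⁻² min⁻¹)
    E → Wy (0.002838 min⁻¹)
    2 Q → 2 Xo (1.764 M⁻¹ min⁻¹)

The ash run gives 19.7% of its J; about the cedar charge, the first rate follows [Q] to the power 1.0 and [J] to the power 1.1. The passing of E into Wy moves the readings by 6.7 times the scatter, root mean square. Put back through the dose, ash's 0.0130 M reads 2.38 M⁻¹, against cedar's 2.27 M⁻¹ at the same time. Oak's reading at 96 min gives 1.62 M⁻¹, less than cedar's 2.27 M⁻¹.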